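Readings and results were computed for an exercise, and the scatter is random.

The vessel holds D and Z in the first phase and Q in the second; G is counted as a fraction of the D charged.

in all of them: Q 0.147 M

|  | D | Z | remark | time | volume of the second phase over the first |
|---|---|---|---|---|---|
| winter | 0.29 M | 0.042 M | run made earlier |  |  |
| spring | 0.46 M | 0.042 M | run made earlier |  |  |
| autumn | 0.21 M | 0.021 M | run made earlier |  |  |
| flask | 0.21 M | 0.0420 M |  | 40 h | 0.25 |

- winter (time / h: G / %): 4.00: 4.3; 8.00: 9.0; 12.0: 13.5; 15.0: 15.1; 20.0: 18.1; 25.0: 20.2
- spring (time / h: G / %): 1.50: 0.7; 5.00: 4.5; 8.00: 8.4; 12.0: 10.8; 20.0: 15.7; 25.0: 18.6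
- autumn (time / h: G / %): 2.00: 0.7; 4.00: 3.6; 6.00: 7.0; 12.0: 14.2; 25.0: 23.0

(readings scatter by 0.5 percentage points)

- in the second phase: Q; everything else is in the first
- charges count per volume of the first phase; a concentration in a rate is the amount of a species over the volume of its own phase; every rate counts per litre of the first phase
- the earlier runs hold the two phases in the same ratio of volumes as the flask asked about

* the G standing at 40 h, as a percentage of the D charged
* the change that raises the amount of G at 40 h, in percent of the D charged most ("none" if none brings more than 2 percentage points) (ash / larch / none)
* amount of G at 40 h, in percent of the D charged, after larch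

The Q charged over the D charged is 0.700 in the flask. This ratio, the ceiling on the fraction G if one Q makes one G, makes Q rather than D the limiting reagent of that ceiling. At 25.0 h the readings of G climb with it: 18.6% at 0.320, 20.2% at 0.507, 23.0% at 0.700, though the last, the autumn run, also holds less Z than the other two.

The autumn run has the charges of D and Q of the flask, so its curve is the guide, but one number is not enough: the flask holds twice the Z of autumn, and the ratio does not contain Z.

The autumn rate reads 0.0120 /h, then 0.00677 /h. The second is 56.4% of the first, less than the 67.0% of D that the autumn run keeps at 25.0 h even if each Z charged takes one D. This reckoning reads the fall as a fading reagent, with a read time of 16.6 h.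

Carried along the autumn curve to 40 h, this reckoning gives about 27.5% for the flask, with its extra Z unpriced. It picks ash, which doubles the ratio; larch is reckoned to trim a lag, read from the autumn readings as about 1.2 percentage points, below 2 points.

The forecast differs, with 31% (27% to 36%), 32% after larch, and best none: “Extra Q does little.”

The flask gives 25.9%, and 26.0% after larch. The best change is ash, gaining 12 points against 0.12 points for larch.

    D + Z → J (k = 0.370 /M/h)
    L ⇌ Q, rate k2*([L] - [Q]/K2) per volume of the first phase (partition coefficient = 2.30, kL = 0.220 /h)
    2 L → E (k = 0.420 /M/h)
    D + L → G (k = 0.220 /M/h)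

The neighbouring flask with 0.17 M of Z keeps the ratio of Q to D at 0.700, and so the same ceiling, while Z over D goes from 0.200 to 0.810 equiv. Yet at 40.0 h this neighbouring flask stands lower in G than the flask: J holds 60.2% of the D charged, G 18.3%, and 21.6% of D remains.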